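**Assumption:** the target is taken exactly as the SMILES defines it (left half in the 10α‑methyl/5β,9β‑H "ent‑labdane" series, cis‑fused enone decalin). Left‑half atom labels (C3, C4, C8, C12, C19…) follow labdane numbering of andrographolide.

## Retrosynthetic overview

1. The last C–O bond (right‑half tertiary carbinol) comes from Markovnikov hydration of a ring alkene on the convex face of the cis‑fused enone.
2. The key disconnection is the central CH2–CH2 bond plus the enone. It is made in one visible‑light three‑component coupling of a lactol‑derived primary radical (left half), an exocyclic 1,3‑diene (right half) and DMSO.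
3. The left half is carved from andrographolide, which supplies C5, C9, C10 and the linker carbon. The side chain is excised, the 8(17)‑alkene becomes the tertiary carbinol, and ring A becomes the oxepane by photochemical decarboxylative hydroperoxidation, Criegee O‑insertion and methyl capture. C3 is inverted by oxidation/reduction.
4. The right half comes from (S)‑carvone: Reetz α‑tert‑alkylation, then ring‑closing metathesis, then methylenation to the diene.
5. Ring order: left, cyclohexane (bought) → γ‑lactone → oxepane; right, carvone ring (bought) → second carbocycle (RCM); the enone is regenerated in the coupling.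

## Route

**Step 1**
Reactants: 1, andrographolide
Product: 2, 8,17‑epoxyandrographolide (epoxide O anti to the C10 methyl)
Conditions: mCPBA, NaHCO3, CH2Cl2, 0 °C
Reagents that add atoms: mCPBA, O=C(OO)c1cccc(Cl)c1
Why: Prilezhaev epoxidation takes only the electron‑rich exocyclic alkene (the enoate alkene is inert), and attack anti to the axial C10 methyl fixes the C8–O configuration.

**Step 2**
Reactants: 2
Product: 3, 13,14,15,16‑tetranor‑ent‑labdane‑3α,8,12,19‑tetraol (8‑OH anti, 8‑CH3 syn to the C10 methyl)
Conditions: O3, CH2Cl2/MeOH, −78 °C; Me2S; then LiAlH4 (excess), THF, 0 → 65 °C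
Reagents that add atoms: ozone, [O-][O+]=O (oxygen of the C12–OH)
Why: Ozonolysis cleaves C12=C13, then hydride reduces the aldehyde and opens the epoxide by SN2 at the CH2 carbon, leaving the C8–O bond and its configuration intact.

**Step 3**
Reactants: 3
Product: 4, 3α‑hydroxy‑12,8‑olide‑19‑oic acid (ent‑3‑hydroxysclareolide‑19‑carboxylic acid)
Conditions: TEMPO (10 mol %), NaClO2, NaOCl (cat.), MeCN/pH 6.7 phosphate buffer, 35 °C; then pH 3
Reagents that add atoms: sodium chlorite, [Na+].[O-]Cl=O
Why: TEMPO/chlorite (Zhao) oxidation converts both primary alcohols to acids and spares the secondary 3‑OH; the γ‑hydroxy acid lactonises onto the tertiary C8–OH.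

**Step 4**
Reactants: 4
Product: 5, 19‑nor‑4‑hydroperoxy‑3α‑hydroxy‑12,8‑olide (C4 epimers, inconsequential)
Conditions: 9‑mesityl‑10‑methylacridinium perchlorate (5 mol %), 2,6‑lutidine, O2 (1 atm), MeCN, 450 nm LEDs, rt
Reagents that add atoms: dioxygen, O=O
Why: Photoredox decarboxylative oxygenation: the excited acridinium oxidises the tertiary carboxylate, CO2 loss gives the C4 radical, and O2 capture then reduction gives the hydroperoxide whose proximal oxygen becomes the oxepane oxygen.

**Step 5**
Reactants: 5
Product: 6, tricyclic oxepane lactone (2,2‑dimethyloxepane trans‑fused to the cyclohexane, C8–O–C12(=O) γ‑lactone; 3‑OH cis to the angular methyl, i.e. 3‑epi)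
Conditions: TFAA, 2,6‑lutidine, CH2Cl2, −40 °C; then AlMe3 (6 equiv), −78 → 0 °C; Rochelle salt, brief K2CO3/MeOH
Reagents that add atoms: trimethylaluminium, C[Al](C)C
Why: Criegee rearrangement of the peroxytrifluoroacetate: C5 migrates to oxygen with retention, in preference to the acyloxy‑deactivated C3 or methyl, and the seven‑membered oxocarbenium is methylated by AlMe3 (C‑glycosylation‑type) to give the gem‑dimethyl ether.

**Step 6**
Reactants: 6
Product: 7, the corresponding oxepan‑3‑one lactone
Conditions: Dess–Martin periodinane, NaHCO3, CH2Cl2, rt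
Reagents that add atoms: none
Why: Dess–Martin oxidation of the only free (secondary) alcohol erases the wrong C3 configuration.

**Step 7**
Reactants: 7
Product: 8, lactol (anomer mixture) with 3‑OH trans to the angular methyl (target C3 configuration)
Conditions: DIBAL‑H (3.2 equiv), CH2Cl2, −78 °C; Rochelle salt
Reagents that add atoms: none
Why: Hydride reduction: the ketone is attacked anti to the pseudo‑axial C4 methyl of the twist‑chair oxepanone (from the angular‑methyl face), giving the carbinol trans to the angular methyl, and the lactone stops at the lactol.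

**Step 8**
Reactants: 8
Product: 9, N‑(lactol‑O)‑phthalimide (N‑alkoxyphthalimide at C12)
Conditions: N‑hydroxyphthalimide, PPh3, DIAD, THF, 0 °C → rt
Reagents that add atoms: N‑hydroxyphthalimide, O=C1c2ccccc2C(=O)N1O
Why: Mitsunobu O‑alkylation occurs at the anomeric hydroxyl; the neopentylic 3‑OH and tertiary positions do not react.

**Step 9**
Reactants: 10, (S)‑(+)‑carvone
Product: 11, kinetic (C6) trimethylsilyl dienol ether of carvone
Conditions: LDA, THF, −78 °C; TMSCl, Et3N
Reagents that add atoms: chlorotrimethylsilane, C[Si](C)(C)Cl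
Why: Kinetic α′‑deprotonation and O‑silylation give the cross‑conjugated 2‑siloxydiene; C5 is untouched.

**Step 10**
Reactants: 12, 2‑methylpent‑4‑en‑2‑ol
Product: 13, 4‑chloro‑4‑methylpent‑1‑ene
Conditions: conc. HCl, CaCl2, 0 °C
Reagents that add atoms: hydrogen chloride, Cl
Why: SN1 conversion of a tertiary alcohol to the tertiary chloride.

**Step 11**
Reactants: 11 and 13
Product: 14, (5S,6S)‑2‑methyl‑6‑(2‑methylpent‑4‑en‑2‑yl)‑5‑(prop‑1‑en‑2‑yl)cyclohex‑2‑en‑1‑one (5,6‑trans)
Conditions: TiCl4 (1.1 equiv), CH2Cl2, −78 → −40 °C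
Reagents that add atoms: none (13 is a numbered reactant)
Why: Reetz α‑tert‑alkylation (SN1 Mukaiyama‑type): the tertiary cation is captured at C6 of the silyl dienol ether anti to the C5 isopropenyl group, forming the quaternary C–C bond.

**Step 12**
Reactants: 14
Product: 15, (4aS,8aS)‑2,5,8,8‑tetramethyl‑4a,7,8,8a‑tetrahydronaphthalen‑1(4H)‑one (trans‑fused)
Conditions: Grubbs II (5 mol %), CH2Cl2, 40 °C
Reagents that add atoms: none
Why: Ring‑closing metathesis of the allyl and isopropenyl groups (loss of ethylene) gives the trisubstituted cyclohexene; the conjugated enone alkene does not take part.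

**Step 13**
Reactants: 15
Product: 16, (4aS,8aS)‑2,5,8,8‑tetramethyl‑1‑methylidene‑1,4,4a,7,8,8a‑hexahydronaphthalene
Conditions: Zn, CH2Br2, TiCl4, THF/CH2Cl2, 0 °C → rt
Reagents that add atoms: dibromomethane, BrCBr
Why: Takai–Lombardo methylenation is non‑basic and tolerates the hindered, epimerisable enone, giving the exocyclic/endocyclic 1,3‑diene.

**Step 14**
Reactants: 9 and 16
Product: 17, trans‑fused enone, formate at the left‑half tertiary oxygen
Conditions: fac‑Ir(ppy)3 (2 mol %), 2,6‑lutidine, DMSO (0.05 M), 450 nm LEDs, rt, Ar; 16 in 2 equiv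
Reagents that add atoms: dimethyl sulfoxide, CS(C)=O (enone oxygen)
Why: Proposed new method: excited Ir(III) reduces the N‑alkoxyphthalimide to the anomeric alkoxy radical, whose β‑scission gives the C8 formate and the primary C11 radical; this adds to the exocyclic CH2 of diene 16, Ir(IV) oxidises the resulting allyl radical (radical‑polar crossover), DMSO traps the cation at the less hindered ring CH, and Kornblum collapse gives the tetrasubstituted enone, redox‑neutral overall. The closest known reactions are photoredox oxo‑alkylation of styrenes with redox‑active esters in DMSO and photoredox alkoxy‑radical β‑fragmentation of N‑alkoxyphthalimides (Suárez‑type lactol fragmentation).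

**Step 15**
Reactants: 17
Product: 18, cis‑fused enone diol (the target lacking the right‑half tertiary OH, with a ring C=C(CH3) alkene in its place)
Conditions: NaOMe, MeOH, 40 °C
Reagents that add atoms: none
Why: Methanolysis removes the formate, and reversible γ‑deprotonation (dienolate) epimerises the allylic ring‑fusion carbon to the cis isomer, which relieves A(1,3) strain between the β‑side chain and the gem‑dimethyl carbon.

**Step 16**
Reactants: 18
Product: 19, target
Conditions: Mn(dpm)3 (10 mol %), PhSiH3, O2 (1 atm), i‑PrOH/CH2Cl2, 0 °C; then P(OEt)3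
Reagents that add atoms: dioxygen, O=O
Why: Mukaiyama (MHAT) hydration gives the Markovnikov tertiary radical, which takes O2 on the convex face of the cis‑fused bicycle (the face of the ring‑fusion hydrogens), setting the carbinol; the tetrasubstituted enone is a poor HAT acceptor.

## Compound list

1 | andrographolide | C[C@@]12CC[C@H]([C@@]([C@H]1CCC(=C)[C@H]2C/C=C/3\[C@@H](COC3=O)O)(C)CO)O | starting material
2 | 8,17‑epoxyandrographolide | C[C@@]12CC[C@H]([C@@]([C@H]1CC[C@@]4(CO4)[C@H]2C/C=C/3\[C@@H](COC3=O)O)(C)CO)O | intermediate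
3 | tetranor‑ent‑labdane‑3α,8,12,19‑tetraol | C[C@@]12CC[C@H]([C@@]([C@H]1CC[C@@](O)(C)[C@H]2CCO)(C)CO)O | intermediate
4 | 3α‑hydroxy‑12,8‑olide‑19‑oic acid | C[C@@]12CC[C@H]([C@@]([C@H]1CC[C@@](OC(=O)C3)(C)[C@H]23)(C)C(=O)O)O | intermediate
5 | 19‑nor‑4‑hydroperoxy‑3α‑hydroxy‑12,8‑olide | C[C@@]12CC[C@H](C([C@H]1CC[C@@](OC(=O)C3)(C)[C@H]23)(C)OO)O | intermediate
6 | oxepane‑cyclohexane γ‑lactone, 3‑epi alcohol | O=C1C[C@H]2[C@]3(C)CC[C@@H](O)C(C)(C)O[C@H]3CC[C@]2(C)O1 | intermediate
7 | oxepan‑3‑one γ‑lactone | O=C1C[C@H]2[C@]3(C)CCC(=O)C(C)(C)O[C@H]3CC[C@]2(C)O1 | intermediate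
8 | lactol with target‑configured 3‑OH | OC1C[C@H]2[C@]3(C)CC[C@H](O)C(C)(C)O[C@H]3CC[C@]2(C)O1 | intermediate
9 | N‑(lactol‑O)‑phthalimide | O=C1c2ccccc2C(=O)N1OC1C[C@H]2[C@]3(C)CC[C@H](O)C(C)(C)O[C@H]3CC[C@]2(C)O1 | intermediate
10 | (S)‑(+)‑carvone | CC(=C)[C@H]1CC=C(C)C(=O)C1 | starting material
11 | carvone kinetic TMS dienol ether | CC(=C)[C@H]1CC=C(C)C(O[Si](C)(C)C)=C1 | intermediate
12 | 2‑methylpent‑4‑en‑2‑ol | CC(C)(O)CC=C | starting material
13 | 4‑chloro‑4‑methylpent‑1‑ene | CC(C)(Cl)CC=C | intermediate
14 | (5S,6S)‑2‑methyl‑6‑(2‑methylpent‑4‑en‑2‑yl)‑5‑(prop‑1‑en‑2‑yl)cyclohex‑2‑en‑1‑one | CC(=C)[C@H]1CC=C(C)C(=O)[C@@H]1C(C)(C)CC=C | intermediate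
15 | (4aS,8aS)‑2,5,8,8‑tetramethyl‑4a,7,8,8a‑tetrahydronaphthalen‑1(4H)‑one | O=C1C(C)=CC[C@H]2[C@H]1C(C)(C)CC=C2C | intermediate
16 | (4aS,8aS)‑2,5,8,8‑tetramethyl‑1‑methylidene‑1,4,4a,7,8,8a‑hexahydronaphthalene | C=C1C(C)=CC[C@H]2[C@H]1C(C)(C)CC=C2C | intermediate
17 | trans‑fused coupled enone, tertiary formate | CC1=C(CC[C@H]2[C@]3(C)CC[C@H](O)C(C)(C)O[C@H]3CC[C@]2(C)OC=O)[C@H]2[C@H](CC1=O)C(C)=CCC2(C)C | intermediate
18 | cis‑fused enone diol | CC1=C(CC[C@H]2[C@]3(C)CC[C@H](O)C(C)(C)O[C@H]3CC[C@]2(C)O)[C@@H]2[C@H](CC1=O)C(C)=CCC2(C)C | intermediate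
19 | target | CC1=C(CC[C@H]2[C@]3(C)CC[C@H](O)C(C)(C)O[C@H]3CC[C@]2(C)O)[C@@H]2[C@H](CC1=O)[C@@](C)(O)CCC2(C)C | target

## Summary

Total steps: 16. Longest linear sequence: 11 (steps 1–8, 14–16); the right‑half branch is 5 steps (9–13).

Steps most likely to fail, with fallbacks:

1. **Step 14 (proposed new three‑component coupling).** Fallback with known chemistry: reduce the C3‑inverted lactone to the triol (LiAlH4), convert the primary alcohol to the iodide (I2/PPh3), bis‑silylate, form the organocerium (t‑BuLi, CeCl3) and add it 1,2 to ketone 15, then PCC oxidative 1,3‑transposition (Dauben–Michno) and desilylation, rejoining at step 15.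
2. **Step 5 (Criegee O‑insertion with methyl capture).** Fallback: acetylate the 3‑OH of 4, Kochi oxidative decarboxylation (Pb(OAc)4/Cu(OAc)2) to the 4‑methylidene compound, ozonolysis to the C4 ketone, Baeyer–Villiger oxidation (C5 migrates) to the seven‑membered lactone, then Tebbe methylenation and TFA/AlMe3 to reach 6.
3. **Step 7 (facial selectivity of the oxepanone reduction).** Fallback: set C3 on the rigid cyclohexane before ring expansion. Protect the acid of 4 as its 2‑(trimethylsilyl)ethyl ester, oxidise C3 (the β‑keto ester does not decarboxylate), reduce with K‑Selectride to the axial alcohol, remove the ester with TBAF, then run steps 4–5 and go directly to lactol formation.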